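Its constants stand for no real mixture; the run is a simulation.

The slow start was what I had to reckon in this flask: the uncatalysed step gives a trickle of released group, and the released group then speeds its own making.

| flask | substrate | reagent | time | remark |
|---|---|---|---|---|
| delta | 37 mM (fed, over 12.0 s) | 0.600 equiv | 15 s | a stirred flask in which substrate is dosed at a steady rate over 12.0 s without added volume, worked up at 15 s |
| zeta | 37 mM | 0.600 equiv |  | one stirred flow tank at steady state, fed with the mixture as stated, mean residence time 15 s |
| eta | 37 mM | 0.600 equiv | 15 s | a closed flask charged with all of it at once and left for 15 s |
| gamma | 37 mM | 0.600 equiv (fed, over 12.0 s) | 15 s | all but reagent at the start; reagent goes in evenly over 12.0 s, the run ends at 15 s |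

1. the set-up with the highest amount of target at the outlet or at the end, in percent of the substrate put in ("none" if the first two lie within 2 percentage points) (delta / zeta / eta / gamma / none)
2. amount of target at the outlet or at the end, in percent of the substrate put in, delta
3. amount of target at the outlet or at the end, in percent of the substrate put in, zeta
4. amount of target at the outlet or at the end, in percent of the substrate put in, eta
5. amount of target at the outlet or at the end, in percent of the substrate put in, gamma

- a species is counted by the substrate in it: one idle adduct or side product counts as two
- amounts and yields of target count idle adduct too
- the stated concentrations are those of everything mixed, before any reaction; amounts are the same in each set-up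
- the feed brings no volume worth counting
- in an amount of target, one idle adduct counts as one target
- run time (delta): 15 s

    substrate + reagent + released group → target + 2 released group (k1 = 370 L² mol⁻² s⁻¹)
    substrate + reagent → target + released group (k2 = 0.027 L mol⁻¹ s⁻¹)
    substrate + target ⇌ idle adduct, settled at all times (K3 = 50 L mol⁻¹)
    substrate → decomposition product (k4 = 2.2 × 10⁻⁵ s⁻¹)
    substrate + target → side product (k5 = 0.34 L mol⁻¹ s⁻¹)

I asked first which numbers had to be known well. Decomposition takes 0.0330 % of the substrate over the run, so its constant hardly matters. The side product could take 18.9 % of the target with substrate as charged, and the idle adduct would lower free substrate by a factor 1.69 with target near the level below; I left both aside as late corrections. The seed, 0.197 % of the charge, is a plain factor in the yield while that yield stays small, as I expected in delta and gamma, and it drops out of my steady-state balance for the zeta tank. The constant of the catalysed step sits in an exponent, and that one must be known well.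

Its measure is the multiplying time 3.29 s, the time in which seed plus released group grows by a factor e with substrate and reagent as charged, a pseudo-first-order growth. In delta and gamma the even dose makes the run count as 9.00 s, and while the yield stays small an error in that constant is multiplied by the number of such times, 2.74 in these two flasks.

Then I worked with the fractions left. Their product falls, for small yields, along a line reaching zero at 37.5 %, which gives a logistic curve: 2.63 % for delta, 2.63 % for gamma, 12.4 % for eta. In the zeta tank, the steady state needs that line to stand at the multiplying time over the residence time, so 29.3 %. My choice was zeta.

The forecast named zeta, with 2.5 %, 32 %, 11.6 % and 2.5 % for delta, zeta, eta and gamma, holding that “the tank has no low steady state because back-mixing supplies catalyst”.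

The simulation gave zeta, with 2.59 %, 32.0 %, 11.8 % and 2.59 % in the same order, so zeta stood 2.7 percentage points above my reckoning.

In gamma the multiplying time of 3.29 s is far shorter than the 19 min half-life of substrate by the uncatalysed step alone, yet the 2.74 multiplying times of the shortened run left 95.7 % of the substrate at the end. With the dose in delta going in over 1.50 s, the count rises to 4.33, the same curve gives 10.6 %, and the run read 10.1 %.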